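Read the stall of the north-east run before trusting any number for the new flasks.

| setting | south-east | north-east | gamma | delta | alpha |
|---|---|---|---|---|---|
| L | 10 mM | 40 mM | 20 mM | 20 mM | 20 mM |
| Z | 24 mM | 24 mM | 24.0 mM | 24.0 mM | 24.0 mM |
| X | 10 mM | 10 mM | 10.0 mM | 10.0 mM | 10.0 mM |
| temperature | 55 °C | 85 °C | 60 °C | 85 °C | 110 °C |
| remark | run made earlier | run made earlier |  |  |  |
| time |  |  | 30 h | 30 h | 30 h |

| run | time / h | J / % | L / % |
|---|---|---|---|
| south-east | 3.00 | 6 | 96 |
| south-east | 4.00 | 5 | 95 |
| south-east | 6.00 | 7 | 92 |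
| south-east | 10.0 | 12 | 88 |
| south-east | 15.0 | 19 | 84 |
| south-east | 25.0 | 23 | 76 |
| south-east | 40.0 | 38 | 61 |
| north-east | 1.33 | 14 | 84 |
| north-east | 3.00 | 24 | 77 |
| north-east | 4.00 | 27 | 70 |
| north-east | 6.00 | 32 | 64 |
| north-east | 8.00 | 39 | 61 |
| north-east | 12.0 | 41 | 58 |

(scatter of a reading: 1.5 percentage points)

- the best flask by amount of J, in percent of the L charged; "all alike" if 1.5 percentage points covers them all (gamma / delta / alpha / all alike)
- amount of J at the end, in percent of the L charged, gamma
- amount of J at the end, in percent of the L charged, delta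
- amount of J at the end, in percent of the L charged, alpha

Two chemists argue over that stall. J moves from 39% to 41% between 8.00 h and 12.0 h, with L read at 58%.

The first says that L + Z and J have come to a balance. She counts one Z per J, so the free Z, z, is the Z charged less the J made: 7.60 mM. Her scale has its zero at the even case, J equal to L. The reading gives 10.8 mM for S, the even-split Z: the free Z at which a balanced flask holds equal J and L. Away from that zero, at one temperature, J/L = z/S. In delta, at the temperature of the north-east run and with J and L sharing the charge, her balance falls at 11.0 mM of J, or 54.8% of the L charged.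

The second says the run stopped on Z, the limiting reagent of north-east, at 1.46 Z per J. Delta has the same Z for half the L. So the same 16.4 mM of J can form, which is 82.0%.

The forecast leans to the first side, a little below her number. It names delta best, with gamma 40%, delta 53% (range 42% to 86%) and alpha 45%. Its caution: “The stall is ambiguous because temperature and L loading changed together.”

The flasks give 35.6% in gamma, 52.7% in delta and 23.3% in alpha. So delta is best, and the forecast's alpha stands 22 percentage points too high.

    L + X → Q (k = 0.00620 L mol⁻¹ min⁻¹, Ea = 103 kJ mol⁻¹)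
    L + Z ⇌ J (K = 450 L mol⁻¹, k = 0.410 L mol⁻¹ min⁻¹, Ea = 72.0 kJ mol⁻¹, ΔH = 8.00 kJ mol⁻¹)
    Z + J → E (k = 0.160 L mol⁻¹ min⁻¹, Ea = 93.0 kJ mol⁻¹)
    L + Z ⇌ D (K = 97.0 L mol⁻¹, k = 0.00560 L mol⁻¹ min⁻¹, Ea = 92.0 kJ mol⁻¹, ΔH = 5.00 kJ mol⁻¹)
    (constants at 110 °C)

The first chemist's delta figure lies 2.1 points above the flask, but her S is not what delta shows. Delta ends with 6.43 mM of Z, so z times L over J there is 3.51 mM, against her 10.8 mM, and E, which her count of Z leaves out, holds 17.2% of the L charged. The second view, Z gone short with L still there, has its region in alpha, which ends with 1.58 mM of Z against 5.64 mM of L. Gamma at 30.0 h makes J 10.8 times faster than it uses it up, each step taken net. For gamma's neighbour with 60 mM of Z, at 60 °C, S read at 85 °C and carried over unchanged puts the balance at 80.3%. That flask computes to 61.9%.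

(All runs are calculated with made-up constants; scatter was added.)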